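**Strategy.** Rings: A (aldehyde-bearing arene), B (trans dioxane), C (central arene), D (cis dioxane), E (catechol). Ring D is disconnected at both C–O bonds to a ring C ortho-bromophenol and an enantiopure trans-epoxide carrying ring E. One domino operation joins them: the phenoxide oxygen para to the ring B attachment opens the epoxide at its benzylic carbon with inversion, and the freed alkoxide is O-arylated at the neighbouring C–Br carbon with retention. This exploits the cis relationship of the aryl-bearing and hydroxymethyl-bearing carbons of ring D and the unequal oxygens of ring C. Ring B is built earlier by mirror logic (cis-epoxide, ortho-fluorophenol, SNAr); deallylation and Wittig homologation finish.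

Key step: step 12

Remark: read from the SMILES, ring B is trans with both dioxane carbons S, and ring D is cis with the aryl-bearing carbon R and the hydroxymethyl-bearing carbon S; the route is planned for exactly this diastereomer.

**Step 1**
Reactants: 1 3-bromo-4-hydroxybenzaldehyde
Product: 2 3-bromo-4-(methoxymethoxy)benzaldehyde
Conditions: MOMCl, i-Pr2NEt, CH2Cl2, 0 °C to rt
Reagents that add atoms: chloromethyl methyl ether, COCCl
Why: Williamson-type O-alkylation of the phenol should mask the ring C oxygen as a base-stable, acid-labile methoxymethyl ether and leave the formyl group untouched.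

**Step 2**
Reactants: 2 3-bromo-4-(methoxymethoxy)benzaldehyde
Product: 3 ethyl (2Z)-3-[3-bromo-4-(methoxymethoxy)phenyl]prop-2-enoate
Conditions: (CF3CH2O)2P(O)CH2CO2Et, KN(SiMe3)2, 18-crown-6, THF, −78 °C
Reagents that add atoms: ethyl 2-[bis(2,2,2-trifluoroethoxy)phosphoryl]acetate, CCOC(=O)CP(=O)(OCC(F)(F)F)OCC(F)(F)F
Why: Still–Gennari variant of the Horner–Wadsworth–Emmons olefination, in which the electron-poor phosphonate under dissociating conditions should eliminate from the kinetic adduct and give the (Z)-cinnamate.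

**Step 3**
Reactants: 3 ethyl (2Z)-3-[3-bromo-4-(methoxymethoxy)phenyl]prop-2-enoate
Product: 4 ethyl (2R,3R)-3-[3-bromo-4-(methoxymethoxy)phenyl]oxirane-2-carboxylate
Conditions: (R,R)-[N,N'-bis(3,5-di-tert-butylsalicylidene)cyclohexane-1,2-diaminato]manganese chloride (5 mol%), 4-phenylpyridine N-oxide (25 mol%), aq NaOCl (pH 11.3), CH2Cl2, 0–4 °C
Reagents that add atoms: sodium hypochlorite, [Na+].[O-]Cl
Why: Jacobsen–Katsuki epoxidation of a conjugated cis-disubstituted alkene, in which the (R,R) trivalent manganese salen catalyst should deliver oxygen to the face that gives the (2R,3R) cis-glycidate; any trans-epoxide from bond rotation would be removed by chromatography.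

**Step 4**
Reactants: 4 ethyl (2R,3R)-3-[3-bromo-4-(methoxymethoxy)phenyl]oxirane-2-carboxylate
Product: 5 [(2S,3R)-3-[3-bromo-4-(methoxymethoxy)phenyl]oxiran-2-yl]methanol
Conditions: NaBH4, EtOH, 0 °C to rt
Reagents that add atoms: none
Why: Hydride reduction of the oxygen-activated glycidic ester should give the primary alcohol without touching the epoxide, the change from 2R to 2S being a priority change only.

**Step 5**
Reactants: 5 [(2S,3R)-3-[3-bromo-4-(methoxymethoxy)phenyl]oxiran-2-yl]methanol
Product: 6 (2S,3R)-3-[3-bromo-4-(methoxymethoxy)phenyl]-2-[(triphenylmethoxy)methyl]oxirane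
Conditions: Ph3CCl, Et3N, DMAP (cat.), CH2Cl2, rt
Reagents that add atoms: trityl chloride, ClC(c1ccccc1)(c1ccccc1)c1ccccc1
Why: Tritylation of the primary alcohol should install a bulky, base-stable, non-migrating ether that also shields the non-benzylic epoxide carbon.

**Step 6**
Reactants: 6 (2S,3R)-3-[3-bromo-4-(methoxymethoxy)phenyl]-2-[(triphenylmethoxy)methyl]oxirane; 7 4-fluoro-3-hydroxybenzaldehyde
Product: 9 (2S,3S)-3-[3-bromo-4-(methoxymethoxy)phenyl]-2-[(triphenylmethoxy)methyl]-2,3-dihydro-1,4-benzodioxine-6-carbaldehyde, via fluoro alcohol 8 (not isolated)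
Conditions: Cs2CO3, DMSO, 80 °C then 110 °C
Reagents that add atoms: none
Why: Domino SN2 epoxide opening and intramolecular SNAr, in which the phenoxide of 7 should attack the benzylic epoxide carbon with inversion (3R to S) and the freed alkoxide should displace the fluoride para to the formyl group through a Meisenheimer adduct with its own C–O bond intact (2S kept), so the cis-epoxide becomes the trans dioxane and the OH and F positions fix which oxygen carries which carbon.

**Step 7**
Reactants: 9 (2S,3S)-3-[3-bromo-4-(methoxymethoxy)phenyl]-2-[(triphenylmethoxy)methyl]-2,3-dihydro-1,4-benzodioxine-6-carbaldehyde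
Product: 10 (2S,3S)-3-(3-bromo-4-hydroxyphenyl)-2-(hydroxymethyl)-2,3-dihydro-1,4-benzodioxine-6-carbaldehyde
Conditions: 6 M aq HCl/THF (1:4), 45 °C
Reagents that add atoms: none
Why: Acid hydrolysis of the methoxymethyl acetal and the trityl ether should free the ring C phenol and the primary alcohol, and since ring B is the thermodynamically preferred trans isomer, reversible benzylic C–O ionisation cannot erode it.

**Step 8**
Reactants: 11 caffeic acid
Product: 12 prop-2-en-1-yl (2E)-3-[3,4-bis(prop-2-en-1-yloxy)phenyl]prop-2-enoate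
Conditions: allyl bromide, K2CO3, DMF, 50 °C
Reagents that add atoms: allyl bromide, C=CCBr
Why: Williamson alkylation of both phenoxides and of the carboxylate should protect the catechol as allyl ethers, which are stable to base and removable under neutral conditions.

**Step 9**
Reactants: 12 prop-2-en-1-yl (2E)-3-[3,4-bis(prop-2-en-1-yloxy)phenyl]prop-2-enoate
Product: 13 (2E)-3-[3,4-bis(prop-2-en-1-yloxy)phenyl]prop-2-en-1-ol
Conditions: i-Bu2AlH, CH2Cl2, −78 °C; aq potassium sodium tartrate
Reagents that add atoms: none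
Why: 1,2-Reduction of the conjugated ester by the aluminium hydride should give the (E)-allylic alcohol without affecting the alkene geometry.

**Step 10**
Reactants: 13 (2E)-3-[3,4-bis(prop-2-en-1-yloxy)phenyl]prop-2-en-1-ol
Product: 14 [(2S,3S)-3-[3,4-bis(prop-2-en-1-yloxy)phenyl]oxiran-2-yl]methanol
Conditions: Ti(Oi-Pr)4 (10 mol%), L-(+)-diethyl tartrate (12 mol%), t-BuOOH, 4 Å molecular sieves, CH2Cl2, −20 °C
Reagents that add atoms: tert-butyl hydroperoxide, CC(C)(C)OO
Why: Sharpless asymmetric epoxidation, in which the titanium tartrate complex binds the allylic hydroxyl and L-(+)-diethyl tartrate should direct oxygen to the face giving the (2S,3S) trans-epoxy alcohol, the allyl ether double bonds being inert to this reagent.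

**Step 11**
Reactants: 14 [(2S,3S)-3-[3,4-bis(prop-2-en-1-yloxy)phenyl]oxiran-2-yl]methanol
Product: 15 (2S,3S)-3-[3,4-bis(prop-2-en-1-yloxy)phenyl]-2-[(prop-2-en-1-yloxy)methyl]oxirane
Conditions: NaH, allyl bromide, n-Bu4NI (cat.), THF/DMF, 0 °C
Reagents that add atoms: allyl bromide, C=CCBr
Why: Williamson etherification of the alkoxide at low temperature in aprotic medium should cap the primary hydroxyl with a non-migrating group without epoxide migration.

**Step 12**
Reactants: 10 (2S,3S)-3-(3-bromo-4-hydroxyphenyl)-2-(hydroxymethyl)-2,3-dihydro-1,4-benzodioxine-6-carbaldehyde; 15 (2S,3S)-3-[3,4-bis(prop-2-en-1-yloxy)phenyl]-2-[(prop-2-en-1-yloxy)methyl]oxirane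
Product: 17 (2S,3S)-3-[(2R,3S)-2-[3,4-bis(prop-2-en-1-yloxy)phenyl]-3-[(prop-2-en-1-yloxy)methyl]-2,3-dihydro-1,4-benzodioxin-6-yl]-2-(hydroxymethyl)-2,3-dihydro-1,4-benzodioxine-6-carbaldehyde, via bromo alcohol 16 (not isolated)
Conditions: Cs2CO3, DMF, 85 °C; then CuI (copper monoiodide, 20 mol%), 1,10-phenanthroline (40 mol%), 110 °C, same flask
Reagents that add atoms: none
Why: The cesium phenoxide of 10, whose oxygen is para to the ring B attachment, should open trans-epoxide 15 at its benzylic carbon by SN2, and the freed secondary alkoxide of 16 should then be O-arylated by copper at the adjacent C–Br carbon (alkoxide coordination, oxidative addition, C–O reductive elimination), which closes ring D. The closest known reaction type is the copper-catalysed domino epoxide ring-opening and intramolecular Ullmann O-arylation of ortho-halophenols with epoxides to give 2,3-dihydro-1,4-benzodioxines. Ring D closes in the six-membered exo mode at the aryl carbon (new C(aryl)–O bond inside the ring, C–Br bond outside), and no other ring size is available because the only other hydroxyl, the ring B CH2OH, cannot reach the bromide. The aryl-bearing carbon should become R by inversion of the 3S epoxide carbon, while the carbon carrying the allyloxymethyl group keeps its 2S configuration because its C–O bond is never broken, so one inversion and one retention on a trans-epoxide give the cis ring. The step needs attack at the benzylic and not the neighbouring epoxide carbon, which the electron-rich aryl group (loosened benzylic C–O bond) and the inductive and steric shielding by the CH2O-allyl group should secure, and it needs the right oxygen on each carbon, which is fixed by the ring C positions of OH and Br. Copper is added only after the phenoxide has been consumed so that diaryl ether formation is avoided, and any phenoxide-triggered reversible opening of ring B through a quinone methide should return the thermodynamic trans isomer.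

**Step 13**
Reactants: 17 (2S,3S)-3-[(2R,3S)-2-[3,4-bis(prop-2-en-1-yloxy)phenyl]-3-[(prop-2-en-1-yloxy)methyl]-2,3-dihydro-1,4-benzodioxin-6-yl]-2-(hydroxymethyl)-2,3-dihydro-1,4-benzodioxine-6-carbaldehyde
Product: 18 (2S,3S)-3-[(2R,3S)-2-(3,4-dihydroxyphenyl)-3-(hydroxymethyl)-2,3-dihydro-1,4-benzodioxin-6-yl]-2-(hydroxymethyl)-2,3-dihydro-1,4-benzodioxine-6-carbaldehyde
Conditions: Pd(PPh3)4 (10 mol%), p-TolSO2H, CH2Cl2/MeOH, rt
Reagents that add atoms: none
Why: Tsuji–Trost-type deallylation, in which zerovalent palladium should ionise each allyl ether to a π-allyl complex that the sulfinate captures as allyl p-tolyl sulfone, under near-neutral conditions at rt that should leave the aldehyde and the cis ring D untouched.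

**Step 14**
Reactants: 18 (2S,3S)-3-[(2R,3S)-2-(3,4-dihydroxyphenyl)-3-(hydroxymethyl)-2,3-dihydro-1,4-benzodioxin-6-yl]-2-(hydroxymethyl)-2,3-dihydro-1,4-benzodioxine-6-carbaldehyde
Product: 19 (2E)-3-{(2S,3S)-3-[(2R,3S)-2-(3,4-dihydroxyphenyl)-3-(hydroxymethyl)-2,3-dihydro-1,4-benzodioxin-6-yl]-2-(hydroxymethyl)-2,3-dihydro-1,4-benzodioxin-6-yl}prop-2-enal
Conditions: Ph3P=CHCHO (1.2 equiv), THF, 55 °C
Reagents that add atoms: (triphenylphosphoranylidene)acetaldehyde, O=CC=P(c1ccccc1)(c1ccccc1)c1ccccc1
Why: Wittig olefination with the stabilised formylmethylene ylide should convert the aryl aldehyde into the (E)-enal, the weakly basic ylide tolerating the free catechol and alcohols.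

**Compound list**

1 | 3-bromo-4-hydroxybenzaldehyde | O=Cc1ccc(O)c(Br)c1 | starting material
2 | 3-bromo-4-(methoxymethoxy)benzaldehyde | O=Cc1ccc(OCOC)c(Br)c1 | intermediate
3 | ethyl (2Z)-3-[3-bromo-4-(methoxymethoxy)phenyl]prop-2-enoate | CCOC(=O)/C=C\c1ccc(OCOC)c(Br)c1 | intermediate
4 | ethyl (2R,3R)-3-[3-bromo-4-(methoxymethoxy)phenyl]oxirane-2-carboxylate (cis-epoxide) | CCOC(=O)[C@@H]1O[C@@H]1c1ccc(OCOC)c(Br)c1 | intermediate
5 | [(2S,3R)-3-[3-bromo-4-(methoxymethoxy)phenyl]oxiran-2-yl]methanol (cis-epoxide) | OC[C@@H]1O[C@@H]1c1ccc(OCOC)c(Br)c1 | intermediate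
6 | (2S,3R)-3-[3-bromo-4-(methoxymethoxy)phenyl]-2-[(triphenylmethoxy)methyl]oxirane (cis-epoxide) | c1ccccc1C(c1ccccc1)(c1ccccc1)OC[C@@H]1O[C@@H]1c1ccc(OCOC)c(Br)c1 | intermediate
7 | 4-fluoro-3-hydroxybenzaldehyde | O=Cc1ccc(F)c(O)c1 | starting material
8 | 3-{(1S,2S)-1-[3-bromo-4-(methoxymethoxy)phenyl]-2-hydroxy-3-(triphenylmethoxy)propoxy}-4-fluorobenzaldehyde (fluoro alcohol) | O=Cc1ccc(F)c(c1)O[C@@H](c1ccc(OCOC)c(Br)c1)[C@H](COC(c1ccccc1)(c1ccccc1)c1ccccc1)O | intermediate
9 | (2S,3S)-3-[3-bromo-4-(methoxymethoxy)phenyl]-2-[(triphenylmethoxy)methyl]-2,3-dihydro-1,4-benzodioxine-6-carbaldehyde (trans) | O=Cc1ccc2c(c1)O[C@@H](c1ccc(OCOC)c(Br)c1)[C@H](COC(c1ccccc1)(c1ccccc1)c1ccccc1)O2 | intermediate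
10 | (2S,3S)-3-(3-bromo-4-hydroxyphenyl)-2-(hydroxymethyl)-2,3-dihydro-1,4-benzodioxine-6-carbaldehyde | O=Cc1ccc2c(c1)O[C@@H](c1ccc(O)c(Br)c1)[C@H](CO)O2 | intermediate
11 | caffeic acid | OC(=O)/C=C/c1ccc(O)c(O)c1 | starting material
12 | prop-2-en-1-yl (2E)-3-[3,4-bis(prop-2-en-1-yloxy)phenyl]prop-2-enoate | C=CCOC(=O)/C=C/c1ccc(OCC=C)c(OCC=C)c1 | intermediate
13 | (2E)-3-[3,4-bis(prop-2-en-1-yloxy)phenyl]prop-2-en-1-ol | OC/C=C/c1ccc(OCC=C)c(OCC=C)c1 | intermediate
14 | [(2S,3S)-3-[3,4-bis(prop-2-en-1-yloxy)phenyl]oxiran-2-yl]methanol (trans-epoxide) | OC[C@@H]1O[C@H]1c1ccc(OCC=C)c(OCC=C)c1 | intermediate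
15 | (2S,3S)-3-[3,4-bis(prop-2-en-1-yloxy)phenyl]-2-[(prop-2-en-1-yloxy)methyl]oxirane (trans-epoxide) | C=CCOC[C@@H]1O[C@H]1c1ccc(OCC=C)c(OCC=C)c1 | intermediate
16 | (2S,3S)-3-{3-bromo-4-[(1R,2S)-1-[3,4-bis(prop-2-en-1-yloxy)phenyl]-2-hydroxy-3-(prop-2-en-1-yloxy)propoxy]phenyl}-2-(hydroxymethyl)-2,3-dihydro-1,4-benzodioxine-6-carbaldehyde (bromo alcohol) | O=Cc1ccc2c(c1)O[C@@H](c1ccc(O[C@H](c3ccc(OCC=C)c(OCC=C)c3)[C@@H](O)COCC=C)c(Br)c1)[C@H](CO)O2 | intermediate
17 | (2S,3S)-3-[(2R,3S)-2-[3,4-bis(prop-2-en-1-yloxy)phenyl]-3-[(prop-2-en-1-yloxy)methyl]-2,3-dihydro-1,4-benzodioxin-6-yl]-2-(hydroxymethyl)-2,3-dihydro-1,4-benzodioxine-6-carbaldehyde | O=Cc1ccc2c(c1)O[C@@H](c1ccc3c(c1)O[C@@H](COCC=C)[C@@H](c1ccc(OCC=C)c(OCC=C)c1)O3)[C@H](CO)O2 | intermediate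
18 | (2S,3S)-3-[(2R,3S)-2-(3,4-dihydroxyphenyl)-3-(hydroxymethyl)-2,3-dihydro-1,4-benzodioxin-6-yl]-2-(hydroxymethyl)-2,3-dihydro-1,4-benzodioxine-6-carbaldehyde | O=Cc1ccc2c(c1)O[C@@H](c1ccc3c(c1)O[C@@H](CO)[C@@H](c1ccc(O)c(O)c1)O3)[C@H](CO)O2 | intermediate
19 | (2E)-3-{(2S,3S)-3-[(2R,3S)-2-(3,4-dihydroxyphenyl)-3-(hydroxymethyl)-2,3-dihydro-1,4-benzodioxin-6-yl]-2-(hydroxymethyl)-2,3-dihydro-1,4-benzodioxin-6-yl}prop-2-enal | O=C/C=C/c1ccc2c(c1)O[C@@H](c1ccc3c(c1)O[C@@H](CO)[C@@H](c1ccc(O)c(O)c1)O3)[C@H](CO)O2 | target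

**Step count.** Total: 14 steps. Longest linear sequence: 10 steps (steps 1–7, then 12, 13, 14); steps 8–11 form the convergent branch.

**Steps most likely to fail**

1. Step 12. What may go wrong: attack of the phenoxide at the non-benzylic epoxide carbon, slow copper O-arylation of the hindered secondary alkoxide with loss of bromine by reduction, or trapping of ring B while it is transiently opened by the para-phenoxide. Fallback, from 10 and 15, back to the route at 17: the two events are separated and the closure is changed from a copper Ullmann coupling to a palladium-catalysed C–O cross-coupling. Cs2CO3 in DMF at 75 °C without copper should give the ring-opened bromo alcohol 16, which is isolated. Pd(OAc)2 with 2-(di-tert-butylphosphino)-1,1'-binaphthyl and Cs2CO3 in toluene at 80 °C should then close ring D with retention at the carbinol carbon (oxidative addition of zerovalent palladium into C–Br, alkoxide binding, reductive elimination); the aryl allyl ethers are expected to survive because no soft nucleophile is present. No compound outside the list is made (F0).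

2. Step 6. What may go wrong: intermolecular fluoride displacement by phenoxide leading to oligomers, or sluggish ring closure at the aldehyde-activated C–F bond. Fallback, from 6, back to the route at 9: the SNAr closure is replaced by an Ullmann closure that does not depend on activation by the formyl group. Commercial 3-hydroxy-4-iodobenzaldehyde (O=Cc1ccc(I)c(O)c1) is used in place of 7. Cs2CO3 in DMF at 80 °C should give 3-{(1S,2S)-1-[3-bromo-4-(methoxymethoxy)phenyl]-2-hydroxy-3-(triphenylmethoxy)propoxy}-4-iodobenzaldehyde F1. CuI (copper monoiodide) with 1,10-phenanthroline at 100 °C should then close ring B at the C–I bond with retention; the ring C bromide is the less reactive halide and cannot be reached intramolecularly.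

3. Step 13. What may go wrong: incomplete cleavage of the aliphatic allyl ether, or epimerisation of the cis ring D by reversible benzylic C–O ionisation in the sulfinic acid medium. Fallback, from 17, back to the route at 18: π-allyl transfer is replaced by isomerisation and enol ether hydrolysis. [Ir(cod)(PMePh2)2]PF6 (activated with H2) in THF at rt should isomerise all three allyl ethers to give (2S,3S)-3-[(2R,3S)-2-{3,4-bis[(1E)-prop-1-en-1-yloxy]phenyl}-3-{[(1E)-prop-1-en-1-yloxy]methyl}-2,3-dihydro-1,4-benzodioxin-6-yl]-2-(hydroxymethyl)-2,3-dihydro-1,4-benzodioxine-6-carbaldehyde F2. HgCl2 and HgO in acetone/H2O at rt should then hydrolyse the propenyl ethers under neutral conditions.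

**Further compounds**

F0 | step 12 | none | none
F1 | step 6 | 3-{(1S,2S)-1-[3-bromo-4-(methoxymethoxy)phenyl]-2-hydroxy-3-(triphenylmethoxy)propoxy}-4-iodobenzaldehyde | O=Cc1ccc(I)c(c1)O[C@@H](c1ccc(OCOC)c(Br)c1)[C@H](COC(c1ccccc1)(c1ccccc1)c1ccccc1)O
F2 | step 13 | (2S,3S)-3-[(2R,3S)-2-{3,4-bis[(1E)-prop-1-en-1-yloxy]phenyl}-3-{[(1E)-prop-1-en-1-yloxy]methyl}-2,3-dihydro-1,4-benzodioxin-6-yl]-2-(hydroxymethyl)-2,3-dihydro-1,4-benzodioxine-6-carbaldehyde | O=Cc1ccc2c(c1)O[C@@H](c1ccc3c(c1)O[C@@H](CO/C=C/C)[C@@H](c1ccc(O/C=C/C)c(O/C=C/C)c1)O3)[C@H](CO)O2
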